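**Retrosynthetic overview** (ring A = γ-lactone, ring B = cyclopentanone, ring C = spiro δ-lactone)
1. Target 27 ⇐ carbinol 26 ⇐ silyl ether 25; ring C is opened at the spiro C–CH2 bond (enolate C-alkylation) and at the ester C–O bond, giving bicyclic β-keto ester 9 and chloro alcohol 21.
2. Ring B of 9 ⇐ intramolecular aldol addition of the ester CH2 of 7 onto its quaternary formyl group, then oxidation (key ring closure).
3. 7 ⇐ formylation/methylation of homoterpenylic acid 5 ⇐ haloform ⇐ lactone 3 ⇐ oxidative cleavage/lactonization of (S)-α-terpineol 1.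
4. 21 ⇐ diol 20 ⇐ Evans deconjugative syn-aldol of senecioyl imide 16 with (R)-α-silyloxy aldehyde 13.
5. Order of ring formation: A (step 1), then B (step 5), then C (step 14).

Assumption: (S)-(−)-α-terpineol of high enantiomeric purity is taken as a commercial terpene; its stereocentre becomes C3a of the target.

**Fragment A (bicyclic β-keto ester 9)**

Step 1
Reactants: 1 (S)-(−)-α-terpineol, 2-[(1S)-4-methylcyclohex-3-en-1-yl]propan-2-ol
Product: 3 (4S)-5,5-dimethyl-4-(3-oxobutyl)oxolan-2-one, via seco hydroxy keto acid 2 (not isolated)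
Conditions: RuCl3 (2 mol %), NaIO4 (4 equiv), EtOAc/MeCN/H2O, rt; 1 M HCl work-up
Reagents that add atoms: sodium periodate, [Na+].[O-]I(=O)(=O)=O (oxygen delivered through the catalytic RuO4 cycle); water, O
Why: Ru-catalysed oxidative cleavage of the trisubstituted ring alkene gives a methyl ketone and a carboxylic acid, and the γ-hydroxy acid lactonizes on acidification to form ring A with the terpineol stereocentre untouched (4S).

Step 2
Reactants: 3 (4S)-5,5-dimethyl-4-(3-oxobutyl)oxolan-2-one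
Product: 5 3-[(3S)-2,2-dimethyl-5-oxooxolan-3-yl]propanoic acid (homoterpenylic acid), via trichloromethyl ketone 4 (not isolated)
Conditions: NaOCl (aq., 3.5 equiv), NaOH, dioxane/H2O, 0 °C → rt; HCl to pH 1
Reagents that add atoms: sodium hydroxide, [Na+].[OH-]
Why: Haloform reaction: exhaustive α-chlorination of the methyl ketone and C–C cleavage by hydroxide remove one carbon and leave the side-chain acid; the lactone is intact after acidification and the stereocentre is not involved.

Step 3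
Reactants: 5 3-[(3S)-2,2-dimethyl-5-oxooxolan-3-yl]propanoic acid
Product: 6 3-[(3S)-4-(hydroxymethylidene)-2,2-dimethyl-5-oxooxolan-3-yl]propanoic acid
Conditions: LiN(i-Pr)2 (3.2 equiv), THF, −78 °C; HCO2Et, −78 → 0 °C; 1 M HCl
Reagents that add atoms: ethyl formate, CCOC=O
Why: The acid is deprotonated first, so the second deprotonation takes place only at the lactone α-CH2 (carboxylate α-protons are far less acidic), and Claisen formylation gives the stable hydroxymethylene lactone; no stereocentre is made.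

Step 4
Reactants: 6 3-[(3S)-4-(hydroxymethylidene)-2,2-dimethyl-5-oxooxolan-3-yl]propanoic acid
Product: 7 methyl 3-[(3S,4S)-4-formyl-2,2,4-trimethyl-5-oxooxolan-3-yl]propanoate
Conditions: MeI (5 equiv), K2CO3 (3 equiv), acetone, reflux
Reagents that add atoms: iodomethane, CI
Why: C-Alkylation of the formyl-lactone enolate (with concurrent esterification of the carboxylate) creates the quaternary centre; MeI attacks anti to the adjacent side chain, so the methyl is cis to C3–H and the formyl group cis to the side chain (4S).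

Step 5 (key ring closure)
Reactants: 7 methyl 3-[(3S,4S)-4-formyl-2,2,4-trimethyl-5-oxooxolan-3-yl]propanoate
Product: 8 methyl (3aS,6aS)-6-hydroxy-3,3,6a-trimethyl-1-oxohexahydro-1H-cyclopenta[c]furan-5-carboxylate (mixture of C5/C6 epimers)
Conditions: lithium 2,2,6,6-tetramethylpiperidide (1.1 equiv), THF, −78 °C, slow addition of 7 to the base; AcOH, −78 °C
Reagents that add atoms: none
Why: Intramolecular aldol addition: the ester CH2 is the only enolizable site and the hindered, hydride-free amide base does not attack the neopentyl aldehyde, so 5-exo addition closes ring B; only the cis-fused ring can form, and the new C5/C6 centres are irrelevant (C6 is oxidized next, C5 is enolizable).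

Step 6
Reactants: 8 methyl (3aS,6aS)-6-hydroxy-3,3,6a-trimethyl-1-oxohexahydro-1H-cyclopenta[c]furan-5-carboxylate
Product: 9 methyl (3aS,6aS)-3,3,6a-trimethyl-1,6-dioxohexahydro-1H-cyclopenta[c]furan-5-carboxylate
Conditions: Dess–Martin periodinane, CH2Cl2, rt
Reagents that add atoms: none
Why: Dess–Martin oxidation of the secondary carbinol gives the β-keto ester and erases the C6 stereocentre; C3a and C6a are untouched.

**Fragment B (chloro alcohol 21)**

Step 7
Reactants: 10 methyl (2R)-2-hydroxy-3-methylbutanoate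
Product: 11 methyl (2R)-2-[(tert-butyldimethylsilyl)oxy]-3-methylbutanoate
Conditions: TBSCl, imidazole, DMF, rt
Reagents that add atoms: tert-butyldimethylsilyl chloride, CC(C)(C)[Si](C)(C)Cl
Why: Imidazole-promoted silylation protects the oxygen that later becomes the isobutyryl ketone; the chiral-pool (R) centre is untouched.

Step 8
Reactants: 11 methyl (2R)-2-[(tert-butyldimethylsilyl)oxy]-3-methylbutanoate
Product: 13 (2R)-2-[(tert-butyldimethylsilyl)oxy]-3-methylbutanal, via aluminium hemiacetal 12 (not isolated)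
Conditions: i-Bu2AlH (1.05 equiv), CH2Cl2, −78 °C; aq. potassium sodium tartrate
Reagents that add atoms: none
Why: Half-reduction of the ester stops at the tetrahedral aluminium hemiacetal at −78 °C, which releases the aldehyde on work-up without epimerizing the α-silyloxy centre.

Step 9
Reactants: 14 (4S)-4-benzyl-1,3-oxazolidin-2-one; 15 3-methylbut-2-enoyl chloride
Product: 16 (4S)-4-benzyl-3-(3-methylbut-2-enoyl)-1,3-oxazolidin-2-one
Conditions: n-BuLi, THF, −78 °C; then 15, −78 → 0 °C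
Reagents that add atoms: none
Why: N-Acylation of the oxazolidinone after deprotonation gives the Evans imide that carries C4', C5' and the isopropenyl carbons.

Step 10
Reactants: 16 (4S)-4-benzyl-3-(3-methylbut-2-enoyl)-1,3-oxazolidin-2-one; 13 (2R)-2-[(tert-butyldimethylsilyl)oxy]-3-methylbutanal
Product: 19 (4S)-4-benzyl-3-[(2S,3S,4R)-4-[(tert-butyldimethylsilyl)oxy]-3-hydroxy-5-methyl-2-(prop-1-en-2-yl)hexanoyl]-1,3-oxazolidin-2-one, via boron dienolate 17 (not isolated), via boron aldolate 18 (not isolated)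
Conditions: Bu2BOTf, Et3N, CH2Cl2, −78 → 0 °C; 13, −78 → 0 °C; pH 7 buffer, MeOH, 30% H2O2
Reagents that add atoms: none
Why: Evans deconjugative syn-aldol: γ-deprotonation gives the (Z)-boron dienolate, which reacts at its α-carbon through a chair Zimmerman–Traxler transition state on the face opposite the benzyl group, setting C2 (S, isopropenyl) and C3 (S, carbinol) syn; the (R)-aldehyde is the matched partner (3,4-anti).

Step 11
Reactants: 19 the aldol adduct
Product: 20 (2R,3S,4R)-4-[(tert-butyldimethylsilyl)oxy]-5-methyl-2-(prop-1-en-2-yl)hexane-1,3-diol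
Conditions: LiBH4, MeOH (2 equiv), Et2O, 0 °C
Reagents that add atoms: none
Why: Reductive cleavage of the imide releases the auxiliary and gives the primary alcohol without touching the stereocentres (the descriptor at C2 changes only through priority).

Step 12
Reactants: 20 (2R,3S,4R)-4-[(tert-butyldimethylsilyl)oxy]-5-methyl-2-(prop-1-en-2-yl)hexane-1,3-diol
Product: 21 (2S,3S,4R)-4-[(tert-butyldimethylsilyl)oxy]-1-chloro-5-methyl-2-(prop-1-en-2-yl)hexan-3-ol
Conditions: PPh3, CCl4, MeCN, rt → 40 °C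
Reagents that add atoms: carbon tetrachloride, ClC(Cl)(Cl)Cl
Why: Appel chlorination converts only the unhindered primary hydroxyl (the secondary one is flanked by two branched carbons) into a leaving group that survives the thermal coupling.

**Union and endgame**

Step 13
Reactants: 9 methyl (3aS,6aS)-3,3,6a-trimethyl-1,6-dioxohexahydro-1H-cyclopenta[c]furan-5-carboxylate; 21 the chloro alcohol
Product: 23 (2S,3S,4R)-4-[(tert-butyldimethylsilyl)oxy]-1-chloro-5-methyl-2-(prop-1-en-2-yl)hexan-3-yl (3aS,6aS)-3,3,6a-trimethyl-1,6-dioxohexahydro-1H-cyclopenta[c]furan-5-carboxylate, via acylketene 22 (not isolated)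
Conditions: DMAP (0.3 equiv), toluene, reflux, 4 Å sieves
Reagents that add atoms: none
Why: Transesterification of the enolizable β-keto ester proceeds through the acylketene and so works with a hindered secondary alcohol; it joins the fragments without touching a stereocentre.

Step 14
Reactants: 23 the tethered β-keto ester
Product: 25 (3aS,5R,6aS,5'S,6'S)-6'-[(1R)-1-[(tert-butyldimethylsilyl)oxy]-2-methylpropyl]-3,3,6a-trimethyl-5'-(prop-1-en-2-yl)tetrahydrospiro[cyclopenta[c]furan-5,3'-oxane]-1,2',6-trione, via primary iodide 24 (not isolated)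
Conditions: NaI, Cs2CO3, DMF (0.02 M), 55 °C
Reagents that add atoms: none
Why: Finkelstein exchange and intramolecular 6-exo C-alkylation of the β-keto ester close ring C and create the spiro centre; the tether delivers the CH2 to the convex face of the bicycle (the side of C3a–H and the angular methyl, away from ring A), giving 5R, and O-alkylation would need an eight-membered ring.

Step 15
Reactants: 25 the silyl ether
Product: 26 (3aS,5R,6aS,5'S,6'S)-6'-[(1R)-1-hydroxy-2-methylpropyl]-3,3,6a-trimethyl-5'-(prop-1-en-2-yl)tetrahydrospiro[cyclopenta[c]furan-5,3'-oxane]-1,2',6-trione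
Conditions: HF·pyridine, pyridine/THF, 0 °C → rt
Reagents that add atoms: none
Why: Base-free fluoride desilylation frees the secondary alcohol without retro-Claisen opening of the β-keto lactones; ring expansion by acyl shift to a seven-membered lactone is unfavourable.

Step 16
Reactants: 26 the secondary alcohol
Product: 27 target CNP0216954.1, (3aS,5R,6aS,5'S,6'S)-3,3,6a-trimethyl-6'-(2-methylpropanoyl)-5'-(prop-1-en-2-yl)tetrahydrospiro[cyclopenta[c]furan-5,3'-oxane]-1,2',6-trione
Conditions: Dess–Martin periodinane, CH2Cl2, rt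
Reagents that add atoms: none
Why: Dess–Martin oxidation gives the isobutyryl ketone under non-basic conditions, so the adjacent α-acyloxy centre C6' is not epimerized.

**Compound list**
1 | (S)-(−)-α-terpineol | CC1=CC[C@H](CC1)C(C)(C)O | starting material
2 | (3S)-3-(2-hydroxypropan-2-yl)-6-oxoheptanoic acid | CC(=O)CC[C@@H](CC(=O)O)C(C)(C)O | intermediate (not isolated)
3 | (4S)-5,5-dimethyl-4-(3-oxobutyl)oxolan-2-one | CC(=O)CC[C@@H]1C(C)(C)OC(=O)C1 | intermediate
4 | (4S)-5,5-dimethyl-4-(4,4,4-trichloro-3-oxobutyl)oxolan-2-one | ClC(Cl)(Cl)C(=O)CC[C@@H]1C(C)(C)OC(=O)C1 | intermediate (not isolated)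
5 | 3-[(3S)-2,2-dimethyl-5-oxooxolan-3-yl]propanoic acid | OC(=O)CC[C@@H]1C(C)(C)OC(=O)C1 | intermediate
6 | 3-[(3S)-4-(hydroxymethylidene)-2,2-dimethyl-5-oxooxolan-3-yl]propanoic acid | OC(=O)CC[C@@H]1C(C)(C)OC(=O)C1=CO | intermediate
7 | methyl 3-[(3S,4S)-4-formyl-2,2,4-trimethyl-5-oxooxolan-3-yl]propanoate | COC(=O)CC[C@@H]1C(C)(C)OC(=O)[C@]1(C)C=O | intermediate
8 | methyl (3aS,6aS)-6-hydroxy-3,3,6a-trimethyl-1-oxohexahydro-1H-cyclopenta[c]furan-5-carboxylate | COC(=O)C1C[C@@H]2C(C)(C)OC(=O)[C@]2(C)C1O | intermediate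
9 | methyl (3aS,6aS)-3,3,6a-trimethyl-1,6-dioxohexahydro-1H-cyclopenta[c]furan-5-carboxylate | COC(=O)C1C[C@@H]2C(C)(C)OC(=O)[C@]2(C)C1=O | intermediate
10 | methyl (2R)-2-hydroxy-3-methylbutanoate | COC(=O)[C@H](O)C(C)C | starting material
11 | methyl (2R)-2-[(tert-butyldimethylsilyl)oxy]-3-methylbutanoate | COC(=O)[C@H](O[Si](C)(C)C(C)(C)C)C(C)C | intermediate
12 | [(2R)-2-[(tert-butyldimethylsilyl)oxy]-1-methoxy-3-methylbutoxy]bis(2-methylpropyl)alumane | COC(O[Al](CC(C)C)CC(C)C)[C@H](O[Si](C)(C)C(C)(C)C)C(C)C | intermediate (not isolated)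
13 | (2R)-2-[(tert-butyldimethylsilyl)oxy]-3-methylbutanal | O=C[C@H](O[Si](C)(C)C(C)(C)C)C(C)C | intermediate
14 | (4S)-4-benzyl-1,3-oxazolidin-2-one | O=C1N[C@@H](Cc2ccccc2)CO1 | starting material
15 | 3-methylbut-2-enoyl chloride | CC(C)=CC(Cl)=O | starting material
16 | (4S)-4-benzyl-3-(3-methylbut-2-enoyl)-1,3-oxazolidin-2-one | CC(C)=CC(=O)N1[C@@H](Cc2ccccc2)COC1=O | intermediate
17 | (4S)-4-benzyl-3-[(1Z)-1-[(dibutylboranyl)oxy]-3-methylbuta-1,3-dien-1-yl]-1,3-oxazolidin-2-one | C=C(C)/C=C(\OB(CCCC)CCCC)N1[C@@H](Cc2ccccc2)COC1=O | intermediate (not isolated)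
18 | O-dibutylboryl aldolate of 19 | C=C(C)[C@H](C(=O)N1[C@@H](Cc2ccccc2)COC1=O)[C@H](OB(CCCC)CCCC)[C@H](O[Si](C)(C)C(C)(C)C)C(C)C | intermediate (not isolated)
19 | (4S)-4-benzyl-3-[(2S,3S,4R)-4-[(tert-butyldimethylsilyl)oxy]-3-hydroxy-5-methyl-2-(prop-1-en-2-yl)hexanoyl]-1,3-oxazolidin-2-one | C=C(C)[C@H](C(=O)N1[C@@H](Cc2ccccc2)COC1=O)[C@H](O)[C@H](O[Si](C)(C)C(C)(C)C)C(C)C | intermediate
20 | (2R,3S,4R)-4-[(tert-butyldimethylsilyl)oxy]-5-methyl-2-(prop-1-en-2-yl)hexane-1,3-diol | C=C(C)[C@H](CO)[C@H](O)[C@H](O[Si](C)(C)C(C)(C)C)C(C)C | intermediate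
21 | (2S,3S,4R)-4-[(tert-butyldimethylsilyl)oxy]-1-chloro-5-methyl-2-(prop-1-en-2-yl)hexan-3-ol | C=C(C)[C@H](CCl)[C@H](O)[C@H](O[Si](C)(C)C(C)(C)C)C(C)C | intermediate
22 | (3aS,6aS)-3,3,6a-trimethyl-5-(oxomethylidene)tetrahydro-1H-cyclopenta[c]furan-1,6(6aH)-dione | O=C=C1C[C@@H]2C(C)(C)OC(=O)[C@]2(C)C1=O | intermediate (not isolated)
23 | (2S,3S,4R)-4-[(tert-butyldimethylsilyl)oxy]-1-chloro-5-methyl-2-(prop-1-en-2-yl)hexan-3-yl (3aS,6aS)-3,3,6a-trimethyl-1,6-dioxohexahydro-1H-cyclopenta[c]furan-5-carboxylate | C=C(C)[C@H](CCl)[C@H](OC(=O)C1C[C@@H]2C(C)(C)OC(=O)[C@]2(C)C1=O)[C@H](O[Si](C)(C)C(C)(C)C)C(C)C | intermediate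
24 | iodo analogue of 23 (1-iodo in place of 1-chloro) | C=C(C)[C@H](CI)[C@H](OC(=O)C1C[C@@H]2C(C)(C)OC(=O)[C@]2(C)C1=O)[C@H](O[Si](C)(C)C(C)(C)C)C(C)C | intermediate (not isolated)
25 | (3aS,5R,6aS,5'S,6'S)-6'-[(1R)-1-[(tert-butyldimethylsilyl)oxy]-2-methylpropyl]-3,3,6a-trimethyl-5'-(prop-1-en-2-yl)tetrahydrospiro[cyclopenta[c]furan-5,3'-oxane]-1,2',6-trione | C=C(C)[C@@H]1C[C@]2(C[C@@H]3C(C)(C)OC(=O)[C@]3(C)C2=O)C(=O)O[C@@H]1[C@H](O[Si](C)(C)C(C)(C)C)C(C)C | intermediate
26 | (3aS,5R,6aS,5'S,6'S)-6'-[(1R)-1-hydroxy-2-methylpropyl]-3,3,6a-trimethyl-5'-(prop-1-en-2-yl)tetrahydrospiro[cyclopenta[c]furan-5,3'-oxane]-1,2',6-trione | C=C(C)[C@@H]1C[C@]2(C[C@@H]3C(C)(C)OC(=O)[C@]3(C)C2=O)C(=O)O[C@@H]1[C@H](O)C(C)C | intermediate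
27 | CNP0216954.1, (3aS,5R,6aS,5'S,6'S)-3,3,6a-trimethyl-6'-(2-methylpropanoyl)-5'-(prop-1-en-2-yl)tetrahydrospiro[cyclopenta[c]furan-5,3'-oxane]-1,2',6-trione | C=C(C)[C@@H]1C[C@]2(C[C@@H]3C(C)(C)OC(=O)[C@]3(C)C2=O)C(=O)O[C@@H]1C(=O)C(C)C | target

**Totals**
Total step count: 16.
Longest linear sequence: 10 (steps 1–6, then 13–16). The other branches are 9 steps (7, 8, 10–12, 13–16) and 8 steps (9–12, 13–16).

**Steps most likely to fail**

Step 5 (ester-enolate aldol onto a hindered formyl group; risks are attack of the base on the aldehyde, deformylation, and retro-aldol formyl transfer on warming). The fallback sets out from 7 and comes back at 9, closing ring B by a Claisen-type acylation instead of an aldol. Pinnick oxidation of 7 (NaClO2, NaH2PO4, 2-methylbut-2-ene, t-BuOH/H2O) gives (3S,4S)-4-(3-methoxy-3-oxopropyl)-3,5,5-trimethyl-2-oxooxolane-3-carboxylic acid F1. Esterification with trimethylsilyldiazomethane (MeOH/toluene) gives methyl (3S,4S)-4-(3-methoxy-3-oxopropyl)-3,5,5-trimethyl-2-oxooxolane-3-carboxylate F2. Dieckmann condensation (potassium tert-butoxide, THF, 0 °C; AcOH) onto the exocyclic ester, which is cis to the side chain, then gives 9 directly.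

Step 10 (deconjugative aldol of a dienolate with a doubly branched α-silyloxy aldehyde; risks are low conversion and α/γ scrambling). The fallback sets out from 13 and comes back at 20, building the C2–C3 stereodiad by epoxide opening instead of an aldol. Still–Gennari olefination of 13 (methyl bis(2,2,2-trifluoroethyl)phosphonoacetate, KN(SiMe3)2, 18-crown-6, THF, −78 °C) gives methyl (2Z,4R)-4-[(tert-butyldimethylsilyl)oxy]-5-methylhex-2-enoate F3. Reduction with i-Bu2AlH (CH2Cl2, −78 °C) gives (2Z,4R)-4-[(tert-butyldimethylsilyl)oxy]-5-methylhex-2-en-1-ol F4. Sharpless epoxidation (Ti(O-i-Pr)4, diethyl L-(+)-tartrate, t-BuOOH, 4 Å sieves, CH2Cl2, −20 °C) gives the cis-epoxy alcohol [(2S,3S)-3-[(1R)-1-[(tert-butyldimethylsilyl)oxy]-2-methylpropyl]oxiran-2-yl]methanol F5. Opening at C2 with inversion by isopropenylmagnesium bromide and CuI (THF, −30 → 0 °C) gives diol 20; attack at C2 is favoured because C3 is shielded by the silyloxy-isobutyl group.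

Step 14 (spiro quaternary centre by intramolecular alkylation; risks are facial selectivity, slow displacement and elimination to a diene). The fallback sets out from 9 and 20 and comes back at 25, making the C–C bond before the C–O bond. Selective iodination of the primary hydroxyl of 20 (I2, PPh3, imidazole, CH2Cl2, 0 °C) gives (2S,3S,4R)-4-[(tert-butyldimethylsilyl)oxy]-1-iodo-5-methyl-2-(prop-1-en-2-yl)hexan-3-ol F6. Intermolecular C-alkylation of 9 with F6 (Cs2CO3, DMF, 40 °C), again from the convex face, gives methyl (3aS,5R,6aS)-5-[(2S,3S,4R)-4-[(tert-butyldimethylsilyl)oxy]-3-hydroxy-5-methyl-2-(prop-1-en-2-yl)hexyl]-3,3,6a-trimethyl-1,6-dioxohexahydro-1H-cyclopenta[c]furan-5-carboxylate F7. Acid-catalysed lactonization (camphorsulfonic acid, toluene, 70 °C, with removal of methanol) closes ring C to give 25; acid is used because an alkoxide would risk retro-Claisen cleavage.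

**Further compounds**
F1 | step 5 | (3S,4S)-4-(3-methoxy-3-oxopropyl)-3,5,5-trimethyl-2-oxooxolane-3-carboxylic acid | COC(=O)CC[C@@H]1C(C)(C)OC(=O)[C@]1(C)C(=O)O
F2 | step 5 | methyl (3S,4S)-4-(3-methoxy-3-oxopropyl)-3,5,5-trimethyl-2-oxooxolane-3-carboxylate | COC(=O)CC[C@@H]1C(C)(C)OC(=O)[C@]1(C)C(=O)OC
F3 | step 10 | methyl (2Z,4R)-4-[(tert-butyldimethylsilyl)oxy]-5-methylhex-2-enoate | COC(=O)/C=C\[C@H](O[Si](C)(C)C(C)(C)C)C(C)C
F4 | step 10 | (2Z,4R)-4-[(tert-butyldimethylsilyl)oxy]-5-methylhex-2-en-1-ol | OC/C=C\[C@H](O[Si](C)(C)C(C)(C)C)C(C)C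
F5 | step 10 | [(2S,3S)-3-[(1R)-1-[(tert-butyldimethylsilyl)oxy]-2-methylpropyl]oxiran-2-yl]methanol | OC[C@@H]1O[C@@H]1[C@H](O[Si](C)(C)C(C)(C)C)C(C)C
F6 | step 14 | (2S,3S,4R)-4-[(tert-butyldimethylsilyl)oxy]-1-iodo-5-methyl-2-(prop-1-en-2-yl)hexan-3-ol | C=C(C)[C@H](CI)[C@H](O)[C@H](O[Si](C)(C)C(C)(C)C)C(C)C
F7 | step 14 | methyl (3aS,5R,6aS)-5-[(2S,3S,4R)-4-[(tert-butyldimethylsilyl)oxy]-3-hydroxy-5-methyl-2-(prop-1-en-2-yl)hexyl]-3,3,6a-trimethyl-1,6-dioxohexahydro-1H-cyclopenta[c]furan-5-carboxylate | C=C(C)[C@H](C[C@]1(C[C@@H]2C(C)(C)OC(=O)[C@]2(C)C1=O)C(=O)OC)[C@H](O)[C@H](O[Si](C)(C)C(C)(C)C)C(C)C
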